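The target in the south-west run climbed and then flattened near 24.1 % over its last 3 readings while the starting material kept falling, so I followed the target against the starting material rather than against time.

the same everywhere: starting material 0.50 M

| charge | partner | second substrate | remark | time |
|---|---|---|---|---|
| south-west | 0.60 equiv | 5 equiv | the very flask that is asked about, followed so far |  |
| flask | 0.600 equiv | 5.00 equiv |  | 5.0 min |

south-west run (percent of the starting material charged)

| time / min | starting material / % | target / % |
|---|---|---|
| 0.167 | 87.3 | 7.3 |
| 0.417 | 74.9 | 13.9 |
| 0.667 | 64.6 | 19.4 |
| 1.00 | 53.4 | 23.4 |
| 1.50 | 41.7 | 22.3 |
| 2.00 | 31.3 | 23.8 |
| 2.50 | 25.2 | 26.3 |

(readings scatter by 1 percentage point)

- a species is counted by the starting material in it: one side product counts as two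
- on the list of suspects stand: starting material + partner -> target; second substrate + partner -> second product; starting material + second substrate -> cross product; partner + target -> over-reaction product; starting material + target -> side product
- the reaction counts as stopped when no species that holds the starting material changes by six tenths of a point or more over the second half of the time

1. which holds at 5.0 min: what has brought the reaction to rest, or that it has not come to rest (all of the starting material has reacted / it is still moving / the partner has run out first)
2. part of the starting material gone at 5.0 min
3. the target standing at 5.0 min, as a percentage of the starting material charged
4. the side product standing at 5.0 min, as a percentage of the starting material charged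
5. amount of target if the flask were left three thousand times as long, in percent of the starting material charged

In that run the target won 0.575 of a point per point of starting material gone up to the first reading, and 0.103 from 1.00 min to 2.50 min, which is less. This net gain per point gone, the net instantaneous yield, carried my reckoning. Every suspect step joins two species, so with the equivalents held, a change of concentration stretches the clock and leaves the gain tied to the starting material left.

The south-west readings from 1.50 min to 2.50 min gave a loss of 0.504 /min, and continued, this left 7.15 % at 5.0 min. The flask would therefore still be moving, with 18 percentage points of starting material lost in the second half. I started from the mean of those last readings, with 32.7 % starting material. Holding the gain at its reading gave an upper bound of 26.8 % target. For the lower bound I let the gain keep falling at its earlier pace, 0.868 per whole charge gone. That made it −0.0652 on this stretch, below zero, and gave 22.5 %.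

The forecast said it is still moving, with 92 % gone, target 25.5 % inside my bracket, side product 2 % and 25.5 % target after the long wait, holding that “side product is small and poorly determined”.

The flask's answer was it is still moving, with 90.4 % gone, target 22.6 %, just above my lower bound of 22.5 % and so inside my bracket, side product 31.9 % and 16.4 % target after the long wait.

    starting material + partner → target (k = 0.0308 /M/s)
    second substrate + partner → second product (k = 1.45 × 10⁻⁴ /M/s)
    starting material + second substrate → cross product (k = 0.00124 /M/s)
    partner + target → over-reaction product (k = 0.00940 /M/s)
    starting material + target → side product (k = 0.0160 /M/s)

From 2.50 min to 5.00 min this flask's gain was −0.137, and at the asked time target was made at 0.471 of the rate at which it was used. The same recipe at 0.30 M left 20.7 % starting material at 5.00 min. From the same starting point, the held gain gives 25.4 % target there and the falling gain gives 24.1 %. That flask held 24.4 % target.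

Readings and results come from a simulation from invented constants; scatter was added.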